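All runs were generated by integration for an exercise, noise included.

| flask | substrate | reagent in the second phase | remark | time | volume of the second phase over the first |
|---|---|---|---|---|---|
| epsilon | 0.29 M | 0.80 equiv | the very flask that is asked about, followed so far |  |  |
| eta | 0.43 M | 0.80 equiv | run made earlier |  |  |
| flask | 0.29 M | 0.800 equiv |  | 2.5 min | 1.0 |

epsilon run (percent of the substrate charged)

| time / s | target / % | substrate / % |
|---|---|---|
| 10.0 | 1.3 | 98.8 |
| 15.0 | 1.8 | 96.5 |
| 30.0 | 5.1 | 93.7 |
| 40.0 | 5.3 | 93.1 |
| 60.0 | 7.8 | 94.3 |

eta run (percent of the substrate charged)

| time / min | target / % | substrate / % |
|---|---|---|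
| 0.500 | 6.6 | 94.1 |
| 1.00 | 9.9 | 88.4 |
| 1.50 | 9.1 | 88.7 |
| 2.00 | 10.0 | 85.5 |
| 2.50 | 10.1 | 87.5 |

(scatter of a reading: 1 percentage point)

- in the second phase: reagent in the second phase; everything else is in the first
- charges count per volume of the first phase; a concentration in a rate is the amount of a species over the volume of its own phase; every rate counts per litre of the first phase
- the earlier runs hold the two phases in the same ratio of volumes as the flask asked about

1. target at 2.5 min, in percent of the substrate charged
2. the change that raises the amount of target at 2.5 min, in percent of the substrate charged most ("none" if none brings more than 2 percentage points) (green / red / none)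
3. amount of target at 2.5 min, in percent of the substrate charged, after red

- green: doubling the amount of reagent in the second phase, all else as stated
- red: doubling the transfer coefficient of the reagent in the second phase, all else as stated

In the eta run the substrate stands above the target at the last reading, 87.5% against 10.1%, yet the target already read 9.9% at 1.00 min, a difference inside the scatter of 1 percentage point. From 1.00 min on the eta target averages 9.78%, which at one reagent per target takes 12.2% of the reagent charged, so I read the stall as a balance.

I reckon 0.359 M⁻¹ for c(target) over c(substrate) times c(reagent in the second phase), each taken as charged less what the target took; this is my stall quotient, an apparent equilibrium constant. For the asked flask, the quotient times 0.29 M is 0.104, and the target share is this times the substrate share left times the equivalents of reagent left. The answer thus sits on both sides, so I iterate. With nothing used I get 8.32%; put back, that gives 6.84%, and once more 7.09%. Reckoned the same way, green gives 13.4%, and red leaves my figure alone: the quotient holds no transfer coefficient.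

The forecast says 9%, above my figure, names green, and gives 9.5% after red, holding that “Faster transfer only speeds the approach to an equilibrium”.

The flask gives 7.14%, and 7.12% after red, with green best by 4.4 points.

    substrate + reagent in the reaction phase ⇌ target (K = 0.990 M⁻¹, k = 0.0140 M⁻¹ s⁻¹)
    reagent in the reaction phase ⇌ reagent in the second phase, rate k2*([reagent in the reaction phase] - [reagent in the second phase]/K2) per volume of the first phase (partition coefficient = 0.340, kL = 0.0700 s⁻¹)
    reagent in the reaction phase → decomposed reagent (k = 0.00570 s⁻¹)
    reagent in the reaction phase + target → over-reacted product (k = 0.0210 M⁻¹ s⁻¹)

In this flask the relaxation half-life of the step to target at 2.50 min, both ways together, is 0.611 min, short against 2.5 min. Put back, this flask's 7.14% returns the stall quotient as 0.364 M⁻¹, an apparent figure below the scheme's 0.99 M⁻¹. For the neighbour with 0.72 M of substrate, same equivalents and time, the rounds run 20.7%, 12.2%, 15.4%, and that flask gives 11.4%.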